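From the earliest seconds, free catalyst in this closed flask works two rounds, one through catalyst intermediate A and one through catalyst intermediate B, and each round has an irreversible exit for the catalyst.

starting material 0.40 M; second substrate 0.500 equiv; capture agent 0.120 M; free catalyst 2.5 mol%

    starting material + free catalyst ⇌ catalyst intermediate A (K1 = 1.1 L mol⁻¹, k1 = 56 L mol⁻¹ s⁻¹)
    catalyst intermediate B → free catalyst + second product (k2 = 1.2 s⁻¹)
    second substrate + free catalyst ⇌ catalyst intermediate B (K3 = 2.5 L mol⁻¹, k3 = 4.6 L mol⁻¹ s⁻¹)
    catalyst intermediate A → free catalyst + target (k4 = 2.7 s⁻¹)
    catalyst intermediate B → spent catalyst (k5 = 0.057 s⁻¹)
    catalyst intermediate A + capture agent → trapped intermediate (k6 = 0.57 L mol⁻¹ s⁻¹)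

- the form that holds most of the catalyst when 50% of the starting material are converted (free catalyst / catalyst intermediate B / trapped intermediate / catalyst intermediate A / spent catalyst)
- its share of the catalyst then

Turned round, the question is what the given numbers would need for the trapped intermediate, an off-cycle sink and no resting state, not to lead.

Follow one molecule of starting material that is truly consumed. It leaves catalyst intermediate A either as target, at 2.7 s⁻¹, or by trapping, at 0.0684 s⁻¹ with the capture agent as charged. The toll φ, the chance that such a molecule ends in trapping, is therefore 2.47%. A molecule that returns to starting material is not consumed, so the backward step stays out of φ. Each trapping event takes one catalyst, and the catalyst charge is 2.5 mol% of the starting material, so 50% conversion is reckoned to put 49.4% of the catalyst in the trapped form.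

The rival is spent catalyst. At the charges, with each intermediate steady against free catalyst, intermediate A stands at 0.417 of free catalyst and intermediate B at 0.297. Trapped intermediate then forms 1.69 times as fast as spent catalyst; in this flask that ratio ρ stands above one, and spent catalyst overtakes the trapped form in the opposite case. If that ratio lasted, spent catalyst would hold 29.3%, leaving 21.3% for the three remaining forms together, less than the trapped share. The reckoning therefore commits to the trapped intermediate at 49.4%.

The forecast also named the trapped intermediate, at 48% (range 43% to 53%), starting from this: “Trapping and product release both draw on intermediate A”.

At 80.2 s the flask holds 48.4% of its catalyst as trapped intermediate and 32.7% as spent catalyst, against the 49.4% reckoned from φ.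

The toll follows conversion, not the clock: at 120 s, with 44.6% of the starting material left in this flask, φ gives 54.7% of the catalyst trapped, and the flask holds 53.5%. The backward run from catalyst intermediate A to starting material and free catalyst stands outside φ but acts on the pace: taking that run away from this flask raises the rate of making target at 50% conversion to 13.6 times the actual one.

(The constants used here come from no measurement; the rest is arithmetic.)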